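**Retrosynthetic overview**

- The route rests on ring carbon C5 of the single ring, the 4-pyranone: a bromine-bearing sp2 carbon between the C4 carbonyl carbon and C6. This is the pattern left when a "CBr" unit is inserted into the C2=C3 enol-ether bond of a furan-3-ol silyl ether.
- Late stage: the C6–Br bond (zincation, then bromine) and the two C1'–Br bonds (radical bromination) are removed, leading back to 3,5-dibromo-2-propyl-4H-pyran-4-one.
- Key disconnection: C4–C5 and C5–C6 are cut, giving 4-bromo-5-propyl-3-(tert-butyldimethylsilyloxy)furan and dibromocarbene from bromoform.
- The silyloxyfuran comes from 5-propylfuran-3(2H)-one by C4 bromination and O-silylation. The furanone comes from a Claisen condensation of pentan-2-one with a silyl-protected glycolate and acid cyclodehydration.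
- Ring order: the five-membered furanone is formed first and is then expanded to the six-membered pyranone. No other ring is made.

Key step: step 5

Remark: the target has no stereocentre, so no enantiomer question arises. The pyranone is numbered throughout with the side chain at C2 (C3 Br, C4 C=O, C5 Br, C6 the last ring position); the systematic name of the target numbers the ring the other way round.

**Step 1**
Reactants: 1 pentan-2-one; 2 ethyl 2-((tert-butyldimethylsilyl)oxy)acetate
Product: 4 1-((tert-butyldimethylsilyl)oxy)heptane-2,4-dione, via lithium enolate 3 (not isolated)
Conditions: 1 (2.2 equiv), LDA (2.1 equiv), THF, −78 °C; then 2 (1.0 equiv), −78 → 0 °C; aq. NH4Cl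
Reagents that add atoms: none
Why: Crossed Claisen condensation in which the kinetic methyl-side lithium enolate is acylated by the inductively activated α-silyloxy ester, the second equivalent of enolate taking up the acidic diketone proton; an ester without a leaving group at its α-carbon is used so that Darzens or alkylation pathways cannot compete.

**Step 2**
Reactants: 4 1-((tert-butyldimethylsilyl)oxy)heptane-2,4-dione
Product: 6 5-propylfuran-3(2H)-one, via hydroxy diketone 5 (not isolated)
Conditions: 2 M aq. HCl, THF, rt
Reagents that add atoms: none
Why: Acid removes the primary silyl ether, and the α'-hydroxy-1,3-diketone should undergo the standard acid-catalysed cyclodehydration to a 3(2H)-furanone (5-exo hemiketal formation at the C4 carbonyl, then loss of water to the vinylogous ester).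

**Step 3**
Reactants: 6 5-propylfuran-3(2H)-one
Product: 7 4-bromo-5-propylfuran-3(2H)-one
Conditions: NBS (1.05 equiv), CH2Cl2, 0 °C, dark
Reagents that add atoms: N-bromosuccinimide, O=C1CCC(=O)N1Br
Why: Electrophilic α-bromination of a vinylogous ester, in which C4 is the nucleophilic β-carbon of the ring enol ether and reacts directly under neutral conditions, whereas C2 could react only through its enol, so no acid or base is added.

**Step 4**
Reactants: 7 4-bromo-5-propylfuran-3(2H)-one
Product: 8 ((4-bromo-5-propylfuran-3-yl)oxy)(tert-butyl)dimethylsilane
Conditions: TBSOTf (1.2 equiv), Et3N (1.5 equiv), CH2Cl2, 0 °C; filtration through basic alumina, used at once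
Reagents that add atoms: tert-butyldimethylsilyl trifluoromethanesulfonate, CC(C)(C)[Si](C)(C)OS(=O)(=O)C(F)(F)F
Why: Soft enolisation and O-silylation (silyl enol ether formation), in which loss of a C2 proton is driven by the gain of furan aromaticity and the hard silyl triflate reacts at oxygen.

**Step 5**
Reactants: 8 ((4-bromo-5-propylfuran-3-yl)oxy)(tert-butyl)dimethylsilane; 9 bromoform
Product: 12 3,5-dibromo-2-propyl-4H-pyran-4-one, via dibromocyclopropane adduct 10 (not isolated), via silyloxypyrylium bromide 11 (not isolated)
Conditions: CHBr3 (1.5 equiv), KOtBu (2.5 equiv), pentane, −20 °C → rt; aq. NH4Cl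
Reagents that add atoms: bromoform (compound 9), BrC(Br)Br
Why: Proposed new method: dibromocarbene, made by α-elimination from bromoform and KOtBu, is electrophilic and should add to the furan C2=C3 bond of 8, attacking first at the unsubstituted α-carbon C2, which is also the β-carbon of the silyl enol ether; the 6,6-dibromo-2-oxabicyclo[3.1.0]hexene 10 should then ionise its endo bromide with disrotatory opening of the shared bond to give the aromatic 4-silyloxypyrylium bromide 11, from which tert-butoxide (or bromide) takes the silyl group and leaves the C4 carbonyl of 12. The closest known reactions are the dihalocarbene one-carbon homologation of cyclic silyl enol ethers to 2-halo-2-enones and the Ciamician–Dennstedt expansion of pyrroles and indoles to 3-halopyridines and 3-haloquinolines; a 3-silyloxyfuran as substrate is the untested element. The six-membered ring is closed by no cyclisation: it arises by electrocyclic cyclopropyl-to-allyl cation ring expansion of the five-membered ring, which forms C4–C5 and C5–C6 with the carbene carbon as C5 carrying its remaining bromine (furan C2, C3, C4 and C5 become pyranone C6, C4, C3 and C2). No stereocentre is present in 12, and the two bridgehead centres of racemic 10 are destroyed on opening. The step needs site selectivity for C2=C3 over C4=C5; this should follow from donation of both the ring oxygen and the silyloxy group into C2=C3 and its free C2 terminus, whereas C4=C5 is tetrasubstituted and carries the deactivating bromine. Anhydrous alkoxide conditions are used so that the silyl enol ether is not hydrolysed, and a furan-3-olate formed by early desilylation would enter the same pathway.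

**Step 6**
Reactants: 12 3,5-dibromo-2-propyl-4H-pyran-4-one
Product: 14 3,5-dibromo-2-(1,1-dibromopropyl)-4H-pyran-4-one, via monobromide 13 (not isolated)
Conditions: NBS (2.3 equiv), hν (visible lamp), PhCF3, 80 °C
Reagents that add atoms: N-bromosuccinimide, O=C1CCC(=O)N1Br
Why: Wohl–Ziegler radical bromination, in which the C1' hydrogens are activated like benzylic ones by conjugation of the radical with the pyranone C2=C3–C4=O unit and the α-bromo radical formed after the first substitution is brominated again at the same carbon; this step is placed before the ring metalation because the C1' hydrogens of 12 are the most acidic ones and would be removed first by an amide base.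

**Step 7**
Reactants: 14 3,5-dibromo-2-(1,1-dibromopropyl)-4H-pyran-4-one
Product: 16 2,3,5-tribromo-6-(1,1-dibromopropyl)-4H-pyran-4-one, via pyranylzinc chloride 15 (not isolated)
Conditions: TMPZnCl·LiCl (1.3 equiv), THF, 0 → 25 °C; then Br2 (1.5 equiv), −40 °C; aq. Na2S2O3
Reagents that add atoms: bromine, BrBr
Why: Deprotonative zincation with the TMP-zinc amide at the only ring C–H, which is acidified by the ring oxygen and the neighbouring C5 bromine (the C2 zincation known for chromones), followed by electrophilic bromination of the carbon–zinc bond; no enolisable C–H is left after step 6 and the mild zinc amide should spare the gem-dibromide.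

**Compound list**

1 | pentan-2-one | CCCC(C)=O | starting material
2 | ethyl 2-((tert-butyldimethylsilyl)oxy)acetate | CCOC(=O)CO[Si](C)(C)C(C)(C)C | starting material
3 | lithium pent-1-en-2-olate (formed in the flask, not isolated) | [Li+].[O-]C(=C)CCC | intermediate
4 | 1-((tert-butyldimethylsilyl)oxy)heptane-2,4-dione | CCCC(=O)CC(=O)CO[Si](C)(C)C(C)(C)C | intermediate
5 | 1-hydroxyheptane-2,4-dione (formed in the flask, not isolated) | CCCC(=O)CC(=O)CO | intermediate
6 | 5-propylfuran-3(2H)-one | CCCC1=CC(=O)CO1 | intermediate
7 | 4-bromo-5-propylfuran-3(2H)-one | CCCC1=C(Br)C(=O)CO1 | intermediate
8 | ((4-bromo-5-propylfuran-3-yl)oxy)(tert-butyl)dimethylsilane | CCCc1occ(O[Si](C)(C)C(C)(C)C)c1Br | intermediate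
9 | bromoform | BrC(Br)Br | starting material
10 | tert-butyldimethyl((4,6,6-tribromo-3-propyl-2-oxabicyclo[3.1.0]hex-3-en-5-yl)oxy)silane (racemic, cis-fused; formed in the flask, not isolated) | CCCC1=C(Br)C2(O[Si](C)(C)C(C)(C)C)C(O1)C2(Br)Br | intermediate
11 | 3,5-dibromo-4-((tert-butyldimethylsilyl)oxy)-2-propylpyrylium bromide (formed in the flask, not isolated) | CCCc1[o+]cc(Br)c(O[Si](C)(C)C(C)(C)C)c1Br.[Br-] | intermediate
12 | 3,5-dibromo-2-propyl-4H-pyran-4-one | CCCc1occ(Br)c(=O)c1Br | intermediate
13 | 3,5-dibromo-2-(1-bromopropyl)-4H-pyran-4-one (racemic; formed in the flask, not isolated) | CCC(Br)c1occ(Br)c(=O)c1Br | intermediate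
14 | 3,5-dibromo-2-(1,1-dibromopropyl)-4H-pyran-4-one | CCC(Br)(Br)c1occ(Br)c(=O)c1Br | intermediate
15 | (3,5-dibromo-6-(1,1-dibromopropyl)-4-oxo-4H-pyran-2-yl)zinc chloride (formed in the flask, not isolated) | CCC(Br)(Br)c1oc([Zn]Cl)c(Br)c(=O)c1Br | intermediate
16 | 2,3,5-tribromo-6-(1,1-dibromopropyl)-4H-pyran-4-one | CCC(Br)(Br)c1oc(Br)c(Br)c(=O)c1Br | target

**Step count and risks**

Total step count: 7. Longest linear sequence: 7 steps (1 → 16).

Steps most likely to fail:

1. Step 5 (proposed new method). The carbene may add without site control, the silyl enol ether may be cleaved and the furan decomposed by the alkoxide before cyclopropanation, or the pyrylium intermediate may be captured at C6 by alkoxide with ring opening instead of losing the silyl group. The fallback uses known pyranone chemistry, sets out from compound 1 and comes back at compound 12. The lithium enolate 3 of pentan-2-one is acylated with methyl 3,3-dimethoxypropanoate (LDA, THF, −78 → 0 °C) to give 1,1-dimethoxyoctane-3,5-dione F1. Trifluoroacetic acid then closes the masked 1,3,5-tricarbonyl compound, with loss of methanol, to 2-propyl-4H-pyran-4-one F2. Bromine in CH2Cl2 followed by pyridine (addition–elimination at both α-positions) should give the 3,5-dibromide 12.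

2. Step 7. The amide base may attack the 1,1-dibromopropyl group (bromine abstraction or loss of HBr to the bromoalkene) faster than it removes the C6 proton. The fallback sets out from compound 12 and comes back at compound 16, and exchanges the order of the last two operations so that no gem-dibromide is present when base is used. Compound 12 is metalated at C6 under in situ trapping conditions (LiTMP added at −78 °C to 12 premixed with ZnCl2 in THF, so that the ring anion is captured as the zinc species before proton transfer from the side chain), and bromine gives 2,3,5-tribromo-6-propyl-4H-pyran-4-one F3. Radical dibromination of C1' with NBS under light, as in step 6, then gives 16. Any side-chain bromide formed through competing lateral deprotonation in this variant is compound 13 and can be returned to step 6.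

3. Step 6. The second hydrogen abstraction at the hindered, electron-poor C1' may be slow, so that bromination stops at the monobromide, moves to C2', or is followed by loss of HBr to the alkene. The fallback sets out from compound 12 and comes back at compound 14, and replaces the radical process by an ionic one. The lateral (vinylogous) lithium enolate of 12 is formed with LiHMDS (1.05 equiv, THF, −78 °C) and brominated at C1' with 1,2-dibromotetrachloroethane to give 13, which is isolated here. The same deprotonation and bromination, run with inverse addition so that no excess base meets the product, gives 14. This fallback makes no compound outside the compound list (F0).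

**Further compounds**

F1 | step 5 | 1,1-dimethoxyoctane-3,5-dione | CCCC(=O)CC(=O)CC(OC)OC
F2 | step 5 | 2-propyl-4H-pyran-4-one | CCCc1cc(=O)cco1
F3 | step 7 | 2,3,5-tribromo-6-propyl-4H-pyran-4-one | CCCc1oc(Br)c(Br)c(=O)c1Br
F0 | step 6 | none | none
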